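The readings were generated by integration with made-up constants.

In a one-step world, starting complex and incoming ligand give complex with one exchanged in a second-order step, so at fixed equivalents the percentage follows starting concentration times elapsed time, which I call the exposure. Here are the flasks, the runs and the questions.

| flask | starting complex | incoming ligand | remark | time |
|---|---|---|---|---|
| elm | 0.20 M | 1.1 equiv | run made earlier |  |
| maple | 0.80 M | 1.1 equiv | run made earlier |  |
| birch | 0.40 M | 0.55 equiv | run made earlier |  |
| flask | 0.40 M | 1.10 equiv |  | 12 min |

- elm (time / min: complex with one exchanged / %): 0.200: 14; 0.417: 22; 0.833: 31; 1.50: 29; 3.00: 30; 6.00: 23; 12.0: 18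
- maple (time / min: complex with one exchanged / %): 0.200: 31; 0.417: 31; 0.833: 27; 1.50: 29; 3.00: 23; 6.00: 17; 12.0: 9
- birch (time / min: complex with one exchanged / %): 0.200: 11; 0.500: 19; 1.50: 22; 4.00: 17; 12.0: 8

(scatter of a reading: 2 percentage points)



- the best time, 12 min at the latest, for complex with one exchanged
- the amount of complex with one exchanged, in percent of the starting complex charged, at that time
- the first time at which complex with one exchanged reaches 22%, in the same percent, in min

Work in powers of ten. In powers of ten, the flask's concentration stands 0.301 above elm's and 0.301 below maple's, and in the one-step world the time to a given percentage moves the opposite way. Elm reads 22% at 0.417 min, so the exposure to that level, the quantity to carry, is 5.00 M·s. With the main step in place, I reckon that the flask reaches 22% at 0.208 min.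

Now add a step that consumes complex with one exchanged as exposure grows, and the climb turns into a ceiling. Elm reads 31% at 0.833 min and maple reads 31% at 0.417 min, exposures of 10.0 M·s and 20.0 M·s, which on the flask's clock are 0.416 min and 0.834 min.

Then add the rest. At the same exposure, 72.0 M·s, elm after 6.00 min reads 23% and maple after 1.50 min reads 29%, lower in the more dilute run with the longer time, against a scatter of 2 percentage points. So I read some of the loss as running on the clock, not on the exposure. Elm has its highest reading, 31%, at 0.833 min, so for the flask I keep a best near that reading inside that window.

The forecast, on the ground that "Rates scale with concentration", gives 30% at 0.6 min and the level at 0.2 min. The flask gives 31.1% at 0.806 min, late in my window, and reaches 22% at 0.191 min.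

    starting complex + incoming ligand ⇌ leaving ligand + complex with one exchanged (K = 0.750, k = 0.0740 L mol⁻¹ s⁻¹)
    complex with one exchanged + incoming ligand ⇌ leaving ligand + complex with two exchanged (K = 0.350, k = 0.0670 L mol⁻¹ s⁻¹)
    starting complex ⇌ dormant form (K = 14.0, k = 0.00220 s⁻¹)
    starting complex + complex with one exchanged → side product (k = 0.0100 L mol⁻¹ s⁻¹)

That first time is an exposure of 4.58 M·s, lower than elm's reading of 5.00 M·s. Of the effects tried on the flask's highest amount by taking them away, the largest single one is that of the reverse step, leaving ligand and complex with one exchanged going back to starting complex and incoming ligand: the flask run without it peaks at 66.1%, not 31.1% . For the flask read at 3.0 min, the exposure is 72.0 M·s, the one shared by elm and maple above, and midway between their readings lies 26.0%. That flask gives 25.5%.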